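The target is an achiral tridepside (rings A, B, C from the methoxylated end to the free acid). Everything rests on building ring B onto an ester that already exists: ring B is an orsellinate whose C1 carboxyl is esterified by the ring C 4-oxygen, so the acetoacetate of the ring C phenol holds the ester carbon and C1 to C3 of ring B. In one operation its bis(silyloxy)diene (ring C as benzyl ester with a transient silyl ether) and ketal-masked acetoacetyl chloride form C3–C4 and C1–C6, close ring B and free its 2-OH and 4-OH. Acylation of the 4-OH with the ring A acid and hydrogenolysis finish.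

Key step: step 6

Remarks on the chemistry
- The target has no stereocentre, axis or stereogenic double bond, so no step has to control configuration.
- Ring C is carried with its 2-OH unprotected (silylated only while the diene exists), not as a benzyl ether. A benzyl ether ortho to an ester carbonyl is prone to chelation-assisted cleavage by TiCl4, and it would have to be installed against the natural 4-OH over 2-OH reactivity. The hydrogen-bonded 2-OH is not expected to compete in either acylation.
- Aromatisation of ring B releases ethylene glycol only, no water. The mono enol ether, the ketene acetal of the diene and the cyclised intermediate are expected as isomer mixtures, which is immaterial; their SMILES carry no geometry.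

Step 1
Reactants: 1 orsellinic acid (2,4-dihydroxy-6-methylbenzoic acid)
Product: 2 benzyl 2,4-dihydroxy-6-methylbenzoate (benzyl orsellinate)
Conditions: BnBr (1.05 equiv), KHCO3, DMF, rt
Reagents that add atoms: benzyl bromide, BrCc1ccccc1
Why: Carboxylate O-alkylation (SN2); hydrogencarbonate deprotonates only the carboxylic acid, so the ester should form at room temperature without touching the phenols and without the heat that decarboxylates orsellinic acid.

Step 2
Reactants: 2 benzyl orsellinate; 3 2,2,6-trimethyl-4H-1,3-dioxin-4-one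
Product: 5 benzyl 2-hydroxy-6-methyl-4-[(3-oxobutanoyl)oxy]benzoate, via acetylketene 4 (not isolated)
Conditions: 3 (1.05 equiv), toluene, 110 °C, acetone distilled off
Reagents that add atoms: none
Why: Thermal retro-hetero-Diels–Alder of the dioxinone releases acetylketene, which should be trapped by the free, more nucleophilic 4-OH (acetoacetylation by acylketene capture) while the 2-OH stays hydrogen-bonded to the benzyl ester.

Step 3
Reactants: 5 benzyl 2-hydroxy-6-methyl-4-[(3-oxobutanoyl)oxy]benzoate
Product: 7 benzyl 4-{[1,3-bis(trimethylsilyloxy)buta-1,3-dien-1-yl]oxy}-6-methyl-2-(trimethylsilyloxy)benzoate, via mono(silyl enol ether) 6 (not isolated)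
Conditions: TMSOTf (3.3 equiv), Et3N (4 equiv), Et2O, 0 °C to rt; pentane extraction, used crude
Reagents that add atoms: trimethylsilyl trifluoromethanesulfonate, C[Si](C)(C)OS(=O)(=O)C(F)(F)F
Why: One-pot soft enolisation of a β-keto ester with silyl triflate and amine, in which the ketone is silylated first, the triflate then activates the ester carbonyl so that the amine removes a γ-proton, and the ring C phenol is silylated in passing, all without a strong base that could attack the aryl ester or the acidic ortho-methyl group.

Step 4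
Reactants: 8 ethyl 2-methyl-1,3-dioxolane-2-acetate
Product: 9 potassium (2-methyl-1,3-dioxolan-2-yl)acetate
Conditions: KOH (1.0 equiv), EtOH–H2O, rt; evaporated, dried in vacuo
Reagents that add atoms: potassium hydroxide, [K+].[OH-]
Why: Saponification under basic conditions keeps the acid-labile dioxolane intact and delivers the carboxylate as a dry salt, never as the free acid.

Step 5
Reactants: 9 potassium (2-methyl-1,3-dioxolan-2-yl)acetate
Product: 10 (2-methyl-1,3-dioxolan-2-yl)acetyl chloride
Conditions: (COCl)2 (1.0 equiv), pyridine (cat.), Et2O, 0 °C; filtered, concentrated cold, used at once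
Reagents that add atoms: oxalyl chloride, ClC(=O)C(=O)Cl
Why: Acid chloride formation from a carboxylate salt with oxalyl chloride gives only KCl, CO and CO2 as by-products, so no HCl arises that could open the ketal.

Step 6
Reactants: 7 benzyl 4-{[1,3-bis(trimethylsilyloxy)buta-1,3-dien-1-yl]oxy}-6-methyl-2-(trimethylsilyloxy)benzoate; 10 (2-methyl-1,3-dioxolan-2-yl)acetyl chloride
Product: 13 benzyl 4-[(2,4-dihydroxy-6-methylbenzoyl)oxy]-2-hydroxy-6-methylbenzoate, via acyclic dioxo ester 11 (not isolated), via cyclised glycol ether 12 (not isolated)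
Conditions: 10 (1.1 equiv), CH2Cl2, −78 °C; TiCl4 (2.5 equiv), −78 to 0 °C; dilute aq. HCl work-up
Reagents that add atoms: none
Why: Mukaiyama-type C-acylation of the diene terminus, the most nucleophilic carbon of the vinylogous ketene acetal, by the acyl chloride forms C3–C4 of ring B and gives 11 as its silyl or titanium enolate; TiCl4 then opens the dioxolane to an oxocarbenium ion that is attacked by the central carbon (C1 of ring B), forming C1–C6 and giving 12. This ring closure is a 6-(enolendo)-exo-trig aldol-type cyclisation, and 12 loses ethylene glycol to a cyclohexadienone that tautomerises to the resorcylate. The closest known reaction type is the TiCl4-mediated formal [3+3] cycloaromatisation of 1-alkoxy-1,3-bis(silyloxy)buta-1,3-dienes with ketal-masked β-keto acid chlorides to alkyl 6-alkyl-2,4-dihydroxybenzoates. No stereocentre is created in the product; the two transient centres of 12 vanish on aromatisation. The step needs the terminus to meet the acyl carbon and the centre the ketal carbon (the reverse order would give the 2,6-dihydroxy-4-methyl isomer), which the higher nucleophilicity of the terminus and the higher electrophilicity of the acyl chloride should secure, helped by mixing diene and chloride before the Lewis acid is added. It also needs C- over O-cyclisation, which low temperature and titanium chelation of the 1,3-dicarbonyl unit favour; the ring C silyl ether falls off on work-up and the benzyl ester is a spectator.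

Step 7
Reactants: 14 methyl orsellinate (methyl 2,4-dihydroxy-6-methylbenzoate)
Product: 15 methyl 2,4-bis(benzyloxy)-6-methylbenzoate
Conditions: BnBr (2.5 equiv), K2CO3, DMF, 60 °C
Reagents that add atoms: benzyl bromide, BrCc1ccccc1
Why: Williamson ether synthesis; warm DMF with excess base and bromide should also alkylate the hydrogen-bonded 2-OH, and the methyl ester is inert.

Step 8
Reactants: 15 methyl 2,4-bis(benzyloxy)-6-methylbenzoate
Product: 16 methyl 4,6-bis(benzyloxy)-3-bromo-2-methylbenzoate (bromine at C5 in orsellinate numbering)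
Conditions: NBS (1.05 equiv), MeCN, 0 °C to rt, dark
Reagents that add atoms: N-bromosuccinimide, BrN1C(=O)CCC1=O
Why: Electrophilic aromatic bromination; C5 is para to the 2-benzyloxy and ortho to the 4-benzyloxy group, the usual halogenation site of 2,4-dialkoxy-6-alkylbenzoates, whereas C3 is crowded between two benzyloxy groups, and a polar solvent without light suppresses benzylic bromination.

Step 9
Reactants: 16 methyl 4,6-bis(benzyloxy)-3-bromo-2-methylbenzoate
Product: 17 methyl 4,6-bis(benzyloxy)-3-methoxy-2-methylbenzoate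
Conditions: NaOMe (5 equiv), CuBr (0.2 equiv), MeOH–DMF, 110 °C
Reagents that add atoms: sodium methoxide, [Na+].[O-]C
Why: Copper-catalysed Ullmann-type methoxylation of an electron-rich aryl bromide, known to tolerate two ortho substituents; methoxide cannot alter a methyl ester and benzyl ethers are base-stable.

Step 10
Reactants: 17 methyl 4,6-bis(benzyloxy)-3-methoxy-2-methylbenzoate
Product: 18 4,6-bis(benzyloxy)-3-methoxy-2-methylbenzoic acid
Conditions: KOH, DMSO–H2O, 90 °C; then cold dilute HCl
Reagents that add atoms: potassium hydroxide, [K+].[OH-]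
Why: Saponification of a di-ortho-substituted benzoate needs hydroxide in hot aqueous DMSO; the ethers are stable and cold acidification avoids decarboxylation.

Step 11
Reactants: 18 4,6-bis(benzyloxy)-3-methoxy-2-methylbenzoic acid; 13 benzyl 4-[(2,4-dihydroxy-6-methylbenzoyl)oxy]-2-hydroxy-6-methylbenzoate
Product: 20 benzyl 4-[(4-{[4,6-bis(benzyloxy)-3-methoxy-2-methylbenzoyl]oxy}-2-hydroxy-6-methylbenzoyl)oxy]-2-hydroxy-6-methylbenzoate, via mixed trifluoroacetic anhydride 19 (not isolated)
Conditions: TFAA (2.5 equiv), toluene, rt; aq. NaHCO3 work-up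
Reagents that add atoms: none
Why: Esterification through the mixed trifluoroacetic anhydride, an acylium-type activation suited to electron-rich 2,6-disubstituted benzoic acids; only the non-chelated ring B 4-OH should be acylated, since both 2-OH groups are hydrogen-bonded to their ester carbonyls, and the acidic medium spares the existing depside bond and the benzyl groups.

Step 12
Reactants: 20 benzyl 4-[(4-{[4,6-bis(benzyloxy)-3-methoxy-2-methylbenzoyl]oxy}-2-hydroxy-6-methylbenzoyl)oxy]-2-hydroxy-6-methylbenzoate
Product: 21 4-[(4-{[4,6-dihydroxy-3-methoxy-2-methylbenzoyl]oxy}-2-hydroxy-6-methylbenzoyl)oxy]-2-hydroxy-6-methylbenzoic acid (target)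
Conditions: H2 (1 atm), 10% Pd/C, EtOAc, rt
Reagents that add atoms: none
Why: Hydrogenolysis of the benzyl ester and both benzyl ethers over palladium; the aryl esters, the aryl methyl ether and the arenes should be untouched at 1 atm and room temperature.

Compound list
1 | orsellinic acid (2,4-dihydroxy-6-methylbenzoic acid) | Cc1cc(O)cc(O)c1C(=O)O | starting material
2 | benzyl 2,4-dihydroxy-6-methylbenzoate | Cc1cc(O)cc(O)c1C(=O)OCc1ccccc1 | intermediate
3 | 2,2,6-trimethyl-4H-1,3-dioxin-4-one | CC1=CC(=O)OC(C)(C)O1 | starting material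
4 | acetylketene (3-oxobut-1-en-1-one) | CC(=O)C=C=O | intermediate (not isolated)
5 | benzyl 2-hydroxy-6-methyl-4-[(3-oxobutanoyl)oxy]benzoate | CC(=O)CC(=O)Oc1cc(C)c(C(=O)OCc2ccccc2)c(O)c1 | intermediate
6 | benzyl 6-methyl-2-(trimethylsilyloxy)-4-{[3-(trimethylsilyloxy)but-2-enoyl]oxy}benzoate (E/Z mixture) | CC(O[Si](C)(C)C)=CC(=O)Oc1cc(C)c(C(=O)OCc2ccccc2)c(O[Si](C)(C)C)c1 | intermediate (not isolated)
7 | benzyl 4-{[1,3-bis(trimethylsilyloxy)buta-1,3-dien-1-yl]oxy}-6-methyl-2-(trimethylsilyloxy)benzoate (E/Z mixture at the ketene acetal) | C=C(O[Si](C)(C)C)C=C(O[Si](C)(C)C)Oc1cc(C)c(C(=O)OCc2ccccc2)c(O[Si](C)(C)C)c1 | intermediate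
8 | ethyl 2-methyl-1,3-dioxolane-2-acetate | CCOC(=O)CC1(C)OCCO1 | starting material
9 | potassium (2-methyl-1,3-dioxolan-2-yl)acetate | CC1(CC(=O)[O-])OCCO1.[K+] | intermediate
10 | (2-methyl-1,3-dioxolan-2-yl)acetyl chloride | CC1(CC(=O)Cl)OCCO1 | intermediate
11 | benzyl 6-methyl-4-{[6-(2-methyl-1,3-dioxolan-2-yl)-3,5-dioxohexanoyl]oxy}-2-(trimethylsilyloxy)benzoate (present as silyl or titanium enolate) | CC1(CC(=O)CC(=O)CC(=O)Oc2cc(C)c(C(=O)OCc3ccccc3)c(O[Si](C)(C)C)c2)OCCO1 | intermediate (not isolated)
12 | benzyl 4-{[2-(2-hydroxyethoxy)-2-methyl-4,6-dioxocyclohexanecarbonyl]oxy}-6-methyl-2-(trimethylsilyloxy)benzoate (mixture of stereoisomers) | CC1(OCCO)CC(=O)CC(=O)C1C(=O)Oc1cc(C)c(C(=O)OCc2ccccc2)c(O[Si](C)(C)C)c1 | intermediate (not isolated)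
13 | benzyl 4-[(2,4-dihydroxy-6-methylbenzoyl)oxy]-2-hydroxy-6-methylbenzoate | Cc1cc(O)cc(O)c1C(=O)Oc1cc(C)c(C(=O)OCc2ccccc2)c(O)c1 | intermediate
14 | methyl orsellinate (methyl 2,4-dihydroxy-6-methylbenzoate) | COC(=O)c1c(C)cc(O)cc1O | starting material
15 | methyl 2,4-bis(benzyloxy)-6-methylbenzoate | COC(=O)c1c(C)cc(OCc2ccccc2)cc1OCc1ccccc1 | intermediate
16 | methyl 4,6-bis(benzyloxy)-3-bromo-2-methylbenzoate | COC(=O)c1c(C)c(Br)c(OCc2ccccc2)cc1OCc1ccccc1 | intermediate
17 | methyl 4,6-bis(benzyloxy)-3-methoxy-2-methylbenzoate | COC(=O)c1c(C)c(OC)c(OCc2ccccc2)cc1OCc1ccccc1 | intermediate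
18 | 4,6-bis(benzyloxy)-3-methoxy-2-methylbenzoic acid | OC(=O)c1c(C)c(OC)c(OCc2ccccc2)cc1OCc1ccccc1 | intermediate
19 | 4,6-bis(benzyloxy)-3-methoxy-2-methylbenzoic trifluoroacetic anhydride | COc1c(OCc2ccccc2)cc(OCc2ccccc2)c(C(=O)OC(=O)C(F)(F)F)c1C | intermediate (not isolated)
20 | benzyl 4-[(4-{[4,6-bis(benzyloxy)-3-methoxy-2-methylbenzoyl]oxy}-2-hydroxy-6-methylbenzoyl)oxy]-2-hydroxy-6-methylbenzoate | COc1c(OCc2ccccc2)cc(OCc2ccccc2)c(C(=O)Oc2cc(C)c(C(=O)Oc3cc(C)c(C(=O)OCc4ccccc4)c(O)c3)c(O)c2)c1C | intermediate
21 | 4-[(4-{[4,6-dihydroxy-3-methoxy-2-methylbenzoyl]oxy}-2-hydroxy-6-methylbenzoyl)oxy]-2-hydroxy-6-methylbenzoic acid | COc1c(O)cc(O)c(C(=O)Oc2cc(C)c(C(=O)Oc3cc(C)c(C(=O)O)c(O)c3)c(O)c2)c1C | target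

Total step count: 12
Longest linear sequence: 6 steps (1, 2, 3, 6, 11, 12; the ring A branch 7 to 12 is equally long)

Steps most likely to fail

Step 6. The order of bond formation may invert (terminus adding to the titanium-opened ketal, which would give the 2,6-dihydroxy-4-methyl ring). The dioxo ester may instead close through oxygen onto the activated aryl ester and expel the ring C phenol, or the Lewis acid may cleave the benzyl ester. The fallback abandons the cycloaromatisation and assembles the esters classically from the ring A end. It sets out from acid 18, which is esterified by the trifluoroacetic anhydride method with purchased 2,4-dihydroxy-6-methylbenzaldehyde (Cc1cc(O)cc(O)c1C=O) at its non-chelated 4-OH to give 4-formyl-3-hydroxy-5-methylphenyl 4,6-bis(benzyloxy)-3-methoxy-2-methylbenzoate F1. Pinnick oxidation (NaClO2, NaH2PO4, 2-methylbut-2-ene, aq. t-BuOH) should convert the aldehyde into 4-{[4,6-bis(benzyloxy)-3-methoxy-2-methylbenzoyl]oxy}-2-hydroxy-6-methylbenzoic acid F2. Carbodiimide coupling of F2 (DCC, toluene, rt) with the 4-OH of benzyl orsellinate 2 comes back to the route at 20.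

Step 3. The second enolisation may stall at the mono enol ether, silylation may occur on carbon, or the ketene acetal may hydrolyse during isolation. The fallback avoids the silyl diene and forms the same bonds in a fixed order through an acylketene. It sets out from dioxinone 3, whose lithium dienolate (LiHMDS, 2 equiv, THF, −78 °C) is C-acylated at the 6-methyl group by chloride 10 to give 2,2-dimethyl-6-[3-(2-methyl-1,3-dioxolan-2-yl)-2-oxopropyl]-4H-1,3-dioxin-4-one F3. Heating F3 with benzyl orsellinate 2 in toluene releases acetone and an acylketene, which the 4-OH of 2 should trap to give benzyl 2-hydroxy-6-methyl-4-{[6-(2-methyl-1,3-dioxolan-2-yl)-3,5-dioxohexanoyl]oxy}benzoate F4, the silicon-free counterpart of 11. TiCl4 in CH2Cl2 at −78 °C then closes the ring onto the ketal carbon with loss of ethylene glycol, and the route is rejoined at 13.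

Step 9. The copper-mediated substitution may stall at the doubly ortho-substituted carbon or be overtaken by reductive loss of bromine. The fallback brings in the oxygen through boron. It sets out from bromide 16: Miyaura borylation (B2pin2, Pd(OAc)2/SPhos, KOAc, dioxane, 90 °C) should give methyl 4,6-bis(benzyloxy)-2-methyl-3-(4,4,5,5-tetramethyl-1,3,2-dioxaborolan-2-yl)benzoate F5. Oxidation (H2O2, NaOH, THF–H2O, 0 °C) gives methyl 4,6-bis(benzyloxy)-3-hydroxy-2-methylbenzoate F6, and O-methylation (MeI, K2CO3, acetone) returns to the route at 17.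

Further compounds
F1 | step 6 | 4-formyl-3-hydroxy-5-methylphenyl 4,6-bis(benzyloxy)-3-methoxy-2-methylbenzoate | COc1c(OCc2ccccc2)cc(OCc2ccccc2)c(C(=O)Oc2cc(C)c(C=O)c(O)c2)c1C
F2 | step 6 | 4-{[4,6-bis(benzyloxy)-3-methoxy-2-methylbenzoyl]oxy}-2-hydroxy-6-methylbenzoic acid | COc1c(OCc2ccccc2)cc(OCc2ccccc2)c(C(=O)Oc2cc(C)c(C(=O)O)c(O)c2)c1C
F3 | step 3 | 2,2-dimethyl-6-[3-(2-methyl-1,3-dioxolan-2-yl)-2-oxopropyl]-4H-1,3-dioxin-4-one | CC1(CC(=O)CC2=CC(=O)OC(C)(C)O2)OCCO1
F4 | step 3 | benzyl 2-hydroxy-6-methyl-4-{[6-(2-methyl-1,3-dioxolan-2-yl)-3,5-dioxohexanoyl]oxy}benzoate | CC1(CC(=O)CC(=O)CC(=O)Oc2cc(C)c(C(=O)OCc3ccccc3)c(O)c2)OCCO1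
F5 | step 9 | methyl 4,6-bis(benzyloxy)-2-methyl-3-(4,4,5,5-tetramethyl-1,3,2-dioxaborolan-2-yl)benzoate | COC(=O)c1c(C)c(B2OC(C)(C)C(C)(C)O2)c(OCc2ccccc2)cc1OCc1ccccc1
F6 | step 9 | methyl 4,6-bis(benzyloxy)-3-hydroxy-2-methylbenzoate | COC(=O)c1c(C)c(O)c(OCc2ccccc2)cc1OCc1ccccc1
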